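**Retrosynthetic overview**
1. Numbering: bridgeheads C1 and C5; enolised tricarbonyl bridge C2–C3–C4 with the 3-hydroxybenzoyl group on C3; carbon bridge C6–C7–C8; bridging ketone C9. Ring A = C1, C2, C3, C4, C5, C9; ring B = C5, C6, C7, C8, C1, C9.
2. Feature that carries the plan: C6, C7 and C8, with the methyl and 4-methylpent-3-enyl groups on C8, add up to one intact geranyl unit attached to C5. Ring B is therefore a C5 geranyl chain whose C7=C8 alkene has been geranylated at C7 and tied back to C1 through C8.
3. Last disconnection: the C7–CH2(geranyl) and C1–C8 bonds are cut together. This opens ring B and gives geranyl diphosphate 18 and the monocyclic, dearomatised (S)-17. In the forward sense a UbiA-type prenyltransferase makes both bonds and sets C1, C7 and C8 in one event.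
4. 17 comes from desilylation and resolution of racemic 15. 15 comes from C-geranylation of the symmetric 3,5-diprenyl acylphloroglucinol 12, whose two reactive ring carbons are equivalent, so no regioisomer can form.
5. Ring A is the phloroglucinol ring of 1 and is present from the start. The aroyl group comes from 3 by aryllithium/Weinreb amide coupling, with its phenol masked as a triisopropylsilyl ether during the alkylations. Ring B is formed last.

Key step: step 12

Assumption: the enolised polycarbonyl compounds 15–17, 20 and 21 are drawn and named as the single tautomer that matches the target SMILES (tautomers interconvert freely, CIP descriptors refer to the drawn form), and 18 is drawn as the free acid although it is handled as its ammonium salt.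

Step 1
Reactants: 1 phloroglucinol
Product: 2 1,3,5-tris(methoxymethoxy)benzene
Conditions: MOMCl (3.6 equiv), i-Pr2NEt (4 equiv), DMF, 0 °C to rt
Reagents that add atoms: chloromethyl methyl ether, COCCl
Why: Threefold O-alkylation (acetal protection of phenols): the hard chloromethyl ether should react at oxygen and not at the ring carbons, and the resulting OCH2OMe groups direct the lithiation in step 4.

Step 2
Reactants: 3 3-hydroxybenzoic acid
Product: 5 3-hydroxy-N-methoxy-N-methylbenzamide, via 1-(3-hydroxybenzoyl)imidazole 4 (not isolated)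
Conditions: 1,1'-carbonyldiimidazole (1.05 equiv), THF, rt; then MeNH(OMe)·HCl (1.2 equiv), rt
Reagents that add atoms: N,O-dimethylhydroxylamine hydrochloride, CNOC.Cl; 1,1'-carbonyldiimidazole, O=C(n1ccnc1)n1ccnc1 (imidazolyl group of 4 only)
Why: Amide formation through an acyl imidazole: the carboxylic acid should be activated much faster than the phenol, and the amine then displaces imidazole from 4 to give the Weinreb amide.

Step 3
Reactants: 5 3-hydroxy-N-methoxy-N-methylbenzamide
Product: 6 N-methoxy-N-methyl-3-(triisopropylsilyloxy)benzamide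
Conditions: i-Pr3SiCl (1.2 equiv), imidazole (2.5 equiv), DMF, rt
Reagents that add atoms: chlorotriisopropylsilane, CC(C)[Si](Cl)(C(C)C)C(C)C
Why: Silyl ether protection of a phenol: among aryl silyl ethers the triisopropylsilyl group should best resist the acid of step 5 and the bases of steps 6 and 8, it keeps the 3'-oxygen from being alkylated there, and it leaves later with fluoride without touching alkenes or enols.

Step 4
Reactants: 2 1,3,5-tris(methoxymethoxy)benzene; 6 N-methoxy-N-methyl-3-(triisopropylsilyloxy)benzamide
Product: 8 [2,4,6-tris(methoxymethoxy)phenyl][3-(triisopropylsilyloxy)phenyl]methanone, via 2,4,6-tris(methoxymethoxy)phenyllithium 7 (not isolated)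
Conditions: 2, n-BuLi (1.05 equiv), THF, 0 °C; then 6, −78 °C to 0 °C; aq. NH4Cl
Reagents that add atoms: n-butyllithium, [Li]CCCC (lithium of 7 only)
Why: Directed ortho-metalation followed by a Weinreb ketone synthesis: the position flanked by two OCH2OMe groups is the most acidic one of 2, and the N-methoxy-N-methyl amide should take up the hindered aryllithium 7 only once, so the acylation needs no Lewis acid that would strip the silyl ether.

Step 5
Reactants: 8 [2,4,6-tris(methoxymethoxy)phenyl][3-(triisopropylsilyloxy)phenyl]methanone
Product: 9 (2,4,6-trihydroxyphenyl)[3-(triisopropylsilyloxy)phenyl]methanone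
Conditions: aq. HCl (cat.), MeOH, 45 °C
Reagents that add atoms: none
Why: Acid-catalysed acetal cleavage (transacetalisation to dimethoxymethane): all three aryl methoxymethyl ethers should fall off under conditions that an aryl triisopropylsilyl ether tolerates, since such ethers are far more sensitive to base than to acid.

Step 6
Reactants: 9 (2,4,6-trihydroxyphenyl)[3-(triisopropylsilyloxy)phenyl]methanone; 10 prenyl bromide (1-bromo-3-methylbut-2-ene)
Product: 12 [2,4,6-trihydroxy-3,5-bis(3-methylbut-2-enyl)phenyl][3-(triisopropylsilyloxy)phenyl]methanone, via monoprenyl ketone 11 (not isolated)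
Conditions: KOH (2.1 equiv), 10 (2.3 equiv), H2O/MeOH, 0 °C to rt, Ar
Reagents that add atoms: none
Why: Twofold C-alkylation of an acylphloroglucinolate in a protic medium, the standard access to 3,5-diprenyl acylphloroglucinols: hydrogen bonding shields the phenoxide oxygens so that the two free ring carbons react, and because the acidic ring hydroxyls take up all the KOH, hardly any free hydroxide remains to attack the silyl ether.

Step 7
Reactants: 13 geraniol
Product: 14 geranyl bromide [(2E)-1-bromo-3,7-dimethylocta-2,6-diene]
Conditions: PBr3 (0.4 equiv), Et2O, −10 °C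
Reagents that add atoms: phosphorus tribromide, BrP(Br)Br
Why: Bromination of a primary allylic alcohol with PBr3 (SN2 on the phosphite ester): at low temperature it should proceed without allylic transposition and with retention of the (E)-alkene.

Step 8
Reactants: 12 [2,4,6-trihydroxy-3,5-bis(3-methylbut-2-enyl)phenyl][3-(triisopropylsilyloxy)phenyl]methanone; 14 geranyl bromide
Product: 15 rac-6-[(2E)-3,7-dimethylocta-2,6-dienyl]-3,5-dihydroxy-2,6-bis(3-methylbut-2-enyl)-4-[3-(triisopropylsilyloxy)benzoyl]cyclohexa-2,4-dien-1-one
Conditions: LiN(SiMe3)2 (2.2 equiv), THF, −78 °C to 0 °C; 14 (1.1 equiv), 0 °C to rt; cold dilute aq. HCl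
Reagents that add atoms: none
Why: Alkylative dearomatisation (C-alkylation of an acylphloroglucinol dianion, the reaction type that leads to lupulone-type compounds): a prenyl-bearing ring carbon should attack the soft allylic bromide in SN2 fashion, the two such carbons of 12 are equivalent so only one constitution can arise, the (E)-alkene is untouched, and C5 forms as a racemate because nothing chiral is present.

Step 9
Reactants: 15 racemic silyl ether
Product: 16 rac-6-[(2E)-3,7-dimethylocta-2,6-dienyl]-3,5-dihydroxy-4-(3-hydroxybenzoyl)-2,6-bis(3-methylbut-2-enyl)cyclohexa-2,4-dien-1-one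
Conditions: n-Bu4NF (1.5 equiv), AcOH (1.5 equiv), THF, 0 °C, Ar
Reagents that add atoms: none
Why: Fluoride-induced cleavage of an aryl silyl ether: the strong Si–F bond drives it, buffering with AcOH keeps the medium from becoming basic enough to degrade the air-sensitive enolate, and C5 is not affected.

Step 10
Reactants: 16 racemic dearomatised acylphloroglucinol
Product: 17 (6S)-6-[(2E)-3,7-dimethylocta-2,6-dienyl]-3,5-dihydroxy-4-(3-hydroxybenzoyl)-2,6-bis(3-methylbut-2-enyl)cyclohexa-2,4-dien-1-one
Conditions: preparative supercritical-fluid chromatography, immobilised amylose tris(3,5-dimethylphenylcarbamate) phase, CO2/MeOH with 0.1% HCO2H, 35 °C; product stored under Ar at −20 °C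
Reagents that add atoms: none
Why: Resolution by chromatography on a chiral stationary phase, routine for racemic dearomatised acylphloroglucinols: it secures C5 as the (S) antipode, the antipodes should be assigned by comparing measured and computed electronic circular dichroism, and the quaternary centre cannot epimerise afterwards.

Step 11
Reactants: 14 geranyl bromide
Product: 18 geranyl diphosphate (ammonium salt, drawn as free acid)
Conditions: (n-Bu4N)3HP2O7 (2 equiv), MeCN, rt; sulfonic acid cation-exchange resin (NH4+ form), aq. NH4HCO3; lyophilisation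
Reagents that add atoms: tris(tetrabutylammonium) hydrogen diphosphate, CCCC[N+](CCCC)(CCCC)CCCC.CCCC[N+](CCCC)(CCCC)CCCC.CCCC[N+](CCCC)(CCCC)CCCC.O=P([O-])([O-])OP(=O)([O-])O
Why: SN2 displacement of a primary allylic bromide by hydrogen diphosphate, the standard synthesis of allylic diphosphates: the lipophilic ammonium salt makes the anion soluble and nucleophilic in MeCN, ion exchange gives the water-soluble salt the enzyme needs, and the (E)-alkene is unchanged.

Step 12
Reactants: 17 (S)-configured dearomatised acylphloroglucinol; 18 geranyl diphosphate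
Product: 21 (1S,5S,7R,8S)-7-[(2E)-3,7-dimethylocta-2,6-dienyl]-4-hydroxy-3-(3-hydroxybenzoyl)-8-methyl-1,5-bis(3-methylbut-2-enyl)-8-(4-methylpent-3-enyl)bicyclo[3.3.1]non-3-ene-2,9-dione, via geranyl cation 19 (not isolated), via C8 tertiary cation 20 (not isolated)
Conditions: microsomal membranes of Saccharomyces cerevisiae expressing the selected UbiA-type prenyltransferase variant, 18 (3 equiv), MgCl2 (10 mM), HEPES–KOH buffer (50 mM, pH 7.5), 2% DMSO, 30 °C, Ar; EtOAc extraction at pH 5; reversed-phase HPLC
Reagents that add atoms: none
Why: Proposed new method: in the MgCl2-loaded pocket the diphosphate of 18 should leave to give the ion-paired allyl cation 19, C7 of the C7=C8 alkene in the C5 geranyl chain of 17 should bond to its CH2 terminus in the Markovnikov sense (charge on tertiary C8, cation 20), and the enol carbon C1 should collapse onto C8 while the departing diphosphate takes the C2–OH proton, which gives 21 directly. The closest known reaction type is the prenylative bicyclisation of dearomatised acylphloroglucinols by membrane-bound UbiA-type prenyltransferases using dimethylallyl diphosphate, so a C10 donor combined with a 3-hydroxybenzoyl acceptor still has to be found by enzyme mining or directed evolution. Ring B (C5–C6–C7–C8–C1–C9) closes by C1–C8 bond formation in a 6-endo-trig mode with respect to the C7=C8 alkene and exo with respect to the C1=C2 enol, through a chair. C7 and C8 follow from anti addition of 19 and C1 across the (E)-alkene in that chair, which puts the new geranyl chain and the 4-methylpent-3-enyl group (trans to C6 on the alkene) equatorial and the methyl group (cis to C6) axial, that is (7R,8S), while C1 becomes (S) because the short tether lets C8 reach only the ring face on which (S)-C5 holds the geranyl chain. The step needs the C7=C8 alkene to react in preference to the three other side-chain alkenes of 17 and the two of the donor, alkylation at carbon and not at an enol oxygen, capture by C1 and not by C3, and no self-cyclisation of 19; the substrate secures part of this, because only the two chains on sp3-hybridised C5 can fold over ring A, they occupy opposite faces so that (S)-C5 turns the choice between them into the facial choice made on binding, and C3 is encumbered and deactivated by its hydrogen-bonded aroyl group, whereas the rest has to come from the shape of the pocket.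

**Compound list**
1 | phloroglucinol (benzene-1,3,5-triol) | Oc1cc(O)cc(O)c1 | starting material
2 | 1,3,5-tris(methoxymethoxy)benzene | COCOc1cc(OCOC)cc(OCOC)c1 | intermediate
3 | 3-hydroxybenzoic acid | O=C(O)c1cccc(O)c1 | starting material
4 | 1-(3-hydroxybenzoyl)imidazole | O=C(c1cccc(O)c1)n1ccnc1 | intermediate
5 | 3-hydroxy-N-methoxy-N-methylbenzamide | CON(C)C(=O)c1cccc(O)c1 | intermediate
6 | N-methoxy-N-methyl-3-(triisopropylsilyloxy)benzamide | CON(C)C(=O)c1cccc(O[Si](C(C)C)(C(C)C)C(C)C)c1 | intermediate
7 | 2,4,6-tris(methoxymethoxy)phenyllithium | [Li]c1c(OCOC)cc(OCOC)cc1OCOC | intermediate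
8 | [2,4,6-tris(methoxymethoxy)phenyl][3-(triisopropylsilyloxy)phenyl]methanone | COCOc1cc(OCOC)c(C(=O)c2cccc(O[Si](C(C)C)(C(C)C)C(C)C)c2)c(OCOC)c1 | intermediate
9 | (2,4,6-trihydroxyphenyl)[3-(triisopropylsilyloxy)phenyl]methanone | O=C(c1cccc(O[Si](C(C)C)(C(C)C)C(C)C)c1)c1c(O)cc(O)cc1O | intermediate
10 | prenyl bromide (1-bromo-3-methylbut-2-ene) | CC(C)=CCBr | starting material
11 | [2,4,6-trihydroxy-3-(3-methylbut-2-enyl)phenyl][3-(triisopropylsilyloxy)phenyl]methanone (monoprenyl ketone) | CC(C)=CCc1c(O)cc(O)c(C(=O)c2cccc(O[Si](C(C)C)(C(C)C)C(C)C)c2)c1O | intermediate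
12 | [2,4,6-trihydroxy-3,5-bis(3-methylbut-2-enyl)phenyl][3-(triisopropylsilyloxy)phenyl]methanone | CC(C)=CCc1c(O)c(CC=C(C)C)c(O)c(C(=O)c2cccc(O[Si](C(C)C)(C(C)C)C(C)C)c2)c1O | intermediate
13 | geraniol | CC(C)=CCC/C(C)=C/CO | starting material
14 | geranyl bromide | CC(C)=CCC/C(C)=C/CBr | intermediate
15 | rac-6-[(2E)-3,7-dimethylocta-2,6-dienyl]-3,5-dihydroxy-2,6-bis(3-methylbut-2-enyl)-4-[3-(triisopropylsilyloxy)benzoyl]cyclohexa-2,4-dien-1-one | CC(C)=CCC/C(C)=C/CC1(CC=C(C)C)C(=O)C(CC=C(C)C)=C(O)C(C(=O)c2cccc(O[Si](C(C)C)(C(C)C)C(C)C)c2)=C1O | intermediate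
16 | rac-6-[(2E)-3,7-dimethylocta-2,6-dienyl]-3,5-dihydroxy-4-(3-hydroxybenzoyl)-2,6-bis(3-methylbut-2-enyl)cyclohexa-2,4-dien-1-one | CC(C)=CCC/C(C)=C/CC1(CC=C(C)C)C(=O)C(CC=C(C)C)=C(O)C(C(=O)c2cccc(O)c2)=C1O | intermediate
17 | (6S)-6-[(2E)-3,7-dimethylocta-2,6-dienyl]-3,5-dihydroxy-4-(3-hydroxybenzoyl)-2,6-bis(3-methylbut-2-enyl)cyclohexa-2,4-dien-1-one | CC(C)=CCC/C(C)=C/C[C@]1(CC=C(C)C)C(=O)C(CC=C(C)C)=C(O)C(C(=O)c2cccc(O)c2)=C1O | intermediate
18 | geranyl diphosphate | CC(C)=CCC/C(C)=C/COP(=O)(O)OP(=O)(O)O | intermediate
19 | geranyl cation (enzyme-bound ion pair) | CC(C)=CCC/C(C)=C/[CH2+] | intermediate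
20 | C8 tertiary cation (C7-geranylated 17, enzyme-bound) | CC(C)=CCC/C(C)=C/C[C@H](C[C@]1(CC=C(C)C)C(=O)C(CC=C(C)C)=C(O)C(C(=O)c2cccc(O)c2)=C1O)[C+](C)CCC=C(C)C | intermediate
21 | (1S,5S,7R,8S)-7-[(2E)-3,7-dimethylocta-2,6-dienyl]-4-hydroxy-3-(3-hydroxybenzoyl)-8-methyl-1,5-bis(3-methylbut-2-enyl)-8-(4-methylpent-3-enyl)bicyclo[3.3.1]non-3-ene-2,9-dione | CC(C)=CCC/C(C)=C/C[C@@H]1C[C@]2(CC=C(C)C)C(=O)[C@@](CC=C(C)C)(C(=O)C(C(=O)c3cccc(O)c3)=C2O)[C@@]1(C)CCC=C(C)C | target

**Total step count:** 12
**Longest linear sequence:** 9 steps (3 → 5 → 6 → 8 → 9 → 12 → 15 → 16 → 17 → 21; steps 2, 3, 4, 5, 6, 8, 9, 10, 12)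

**Three steps most likely to fail**

1. Step 12.

What may go wrong: no variant may bind the C10 donor and this acceptor productively. Hydrolysis of 18, geranylation at oxygen, attack by another alkene, capture of C8 by C3 or plain lack of turnover would then prevail.

Fallback by known chemistry, setting out from 12 and 14 and coming back at 21: the C7–geranyl bond is made first by an auxiliary-controlled enolate alkylation, and only the C1–C8 bond is left to a chemical cation cyclisation.

Commercial (E)-geranic acid is coupled with (S)-4-benzyl-2-oxazolidinone (EDC·HCl, DMAP, CH2Cl2) to give (S)-4-benzyl-3-[(2E)-3,7-dimethylocta-2,6-dienoyl]oxazolidin-2-one F1. NaN(SiMe3)2 (THF, −78 °C) takes a proton from the methyl group on C3 of the acyl chain. Bromide 14 then alkylates the dienolate at the α-carbon on the face away from the benzyl group (deconjugative Evans alkylation). This should give (S)-4-benzyl-3-[(2S,4E)-5,9-dimethyl-2-(6-methylhepta-1,5-dien-2-yl)deca-4,8-dienoyl]oxazolidin-2-one F2, with the future C7 centre in place and a 1,1-disubstituted alkene at the future C8.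

LiBH4 (Et2O/MeOH, 0 °C) removes the auxiliary and gives (2S,4E)-5,9-dimethyl-2-(6-methylhepta-1,5-dien-2-yl)deca-4,8-dien-1-ol F3. Tf2O/2,6-lutidine (CH2Cl2, −78 °C) converts it into (2S,4E)-5,9-dimethyl-2-(6-methylhepta-1,5-dien-2-yl)deca-4,8-dienyl trifluoromethanesulfonate F4, which is used at once.

Alkylative dearomatisation of 12 (LiN(SiMe3)2, THF, −78 °C to rt) with F4 should give (6S)-6-[(2R,4E)-5,9-dimethyl-2-(6-methylhepta-1,5-dien-2-yl)deca-4,8-dienyl]-3,5-dihydroxy-2,6-bis(3-methylbut-2-enyl)-4-[3-(triisopropylsilyloxy)benzoyl]cyclohexa-2,4-dien-1-one F5. The reaction has no reason to be selective at C5. The C7 centre turns the outcome into a diastereomer problem, however, so silica gel suffices and the chiral chromatography of step 10 falls away.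

Neat HCO2H at rt protonates the 1,1-disubstituted alkene at its CH2 end, and C1 closes onto C8. This biomimetic cationic cyclisation is known for dearomatised acylphloroglucinols with a 2-isopropenylalkyl side chain and free prenyl groups. It should give (1S,5S,7R,8S)-7-[(2E)-3,7-dimethylocta-2,6-dienyl]-4-hydroxy-8-methyl-1,5-bis(3-methylbut-2-enyl)-8-(4-methylpent-3-enyl)-3-[3-(triisopropylsilyloxy)benzoyl]bicyclo[3.3.1]non-3-ene-2,9-dione F6. Here C8 is controlled only by the chair preference of the larger group for the equatorial site, so a chromatographic purification has to be expected. n-Bu4NF/AcOH as in step 9 then gives 21.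

2. Step 8.

What may go wrong: alkylation at an enolate oxygen, a second alkylation or SN2' attack may outrun bond formation at the hindered, already substituted ring carbon.

Fallback, setting out from 12 and 13 and coming back at 15: the bromide is replaced by a π-allyl complex, which changes the hard/soft balance (Tsuji–Trost allylation). Geraniol 13 is converted with ClCO2Me/pyridine (CH2Cl2, 0 °C) into geranyl methyl carbonate F7. With Pd(PPh3)4 (5 mol%, THF, rt) the zerovalent palladium ionises F7, and the methoxide released after loss of CO2 deprotonates 12. The soft carbon nucleophile should then attack the unsubstituted terminus of the syn π-geranyl ligand. Any aryl or enol allyl ether is re-ionised by the catalyst, so material should funnel to the irreversibly C-alkylated 15.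

3. Step 10.

What may go wrong: exchange between tautomers may broaden the peaks, and the small difference between a prenyl and a geranyl chain may give too little chiral recognition for a preparative separation. The antipodes may also be assigned the wrong way round.

Fallback, setting out from 16 and coming back at 21: the separation is left to the enzyme of step 12 (enzymatic kinetic resolution). Racemic 16 is incubated with 18 under the conditions of step 12. Only the antipode whose geranyl chain lies on the face that fits the pocket should be turned over in the wanted way. Any turnover of the other antipode through its prenyl alkene would change the constitution and not the handedness, so ordinary reversed-phase HPLC would remove it together with unreacted material. The enantiomeric purity of 21 is then checked on a chiral phase. This fallback makes no new compound (F0).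

**Further compounds**
F1 | step 12 | (S)-4-benzyl-3-[(2E)-3,7-dimethylocta-2,6-dienoyl]oxazolidin-2-one | CC(C)=CCC/C(C)=C/C(=O)N1C(=O)OC[C@@H]1Cc1ccccc1
F2 | step 12 | (S)-4-benzyl-3-[(2S,4E)-5,9-dimethyl-2-(6-methylhepta-1,5-dien-2-yl)deca-4,8-dienoyl]oxazolidin-2-one | CC(C)=CCC/C(C)=C/C[C@H](C(=O)N1C(=O)OC[C@@H]1Cc1ccccc1)C(=C)CCC=C(C)C
F3 | step 12 | (2S,4E)-5,9-dimethyl-2-(6-methylhepta-1,5-dien-2-yl)deca-4,8-dien-1-ol | CC(C)=CCC/C(C)=C/C[C@H](CO)C(=C)CCC=C(C)C
F4 | step 12 | (2S,4E)-5,9-dimethyl-2-(6-methylhepta-1,5-dien-2-yl)deca-4,8-dienyl trifluoromethanesulfonate | CC(C)=CCC/C(C)=C/C[C@H](COS(=O)(=O)C(F)(F)F)C(=C)CCC=C(C)C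
F5 | step 12 | (6S)-6-[(2R,4E)-5,9-dimethyl-2-(6-methylhepta-1,5-dien-2-yl)deca-4,8-dienyl]-3,5-dihydroxy-2,6-bis(3-methylbut-2-enyl)-4-[3-(triisopropylsilyloxy)benzoyl]cyclohexa-2,4-dien-1-one | CC(C)=CCC/C(C)=C/C[C@H](C[C@]1(CC=C(C)C)C(=O)C(CC=C(C)C)=C(O)C(C(=O)c2cccc(O[Si](C(C)C)(C(C)C)C(C)C)c2)=C1O)C(=C)CCC=C(C)C
F6 | step 12 | (1S,5S,7R,8S)-7-[(2E)-3,7-dimethylocta-2,6-dienyl]-4-hydroxy-8-methyl-1,5-bis(3-methylbut-2-enyl)-8-(4-methylpent-3-enyl)-3-[3-(triisopropylsilyloxy)benzoyl]bicyclo[3.3.1]non-3-ene-2,9-dione | CC(C)=CCC/C(C)=C/C[C@@H]1C[C@]2(CC=C(C)C)C(=O)[C@@](CC=C(C)C)(C(=O)C(C(=O)c3cccc(O[Si](C(C)C)(C(C)C)C(C)C)c3)=C2O)[C@@]1(C)CCC=C(C)C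
F7 | step 8 | geranyl methyl carbonate | CC(C)=CCC/C(C)=C/COC(=O)OC
F0 | step 10 | none | none
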